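**Retrosynthetic overview**
1. The bridged acetal is opened to a β-hydroxy methyl ketone that carries a masked ortho-formyl group on ring A and an ortho-phenol on ring B; the acid-triggered closure of the isochroman and 1,3-dioxine rings comes last.
2. The β-hydroxy ketone comes from an auxiliary-controlled anti-aldol between a ring-A arylacetyl thiazolidinethione and a ring-B isoquinoline-7-carbaldehyde (key C–C bond, both carbon stereocentres); the acyl group is then taken to the methyl ketone via the Weinreb amide.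
3. Both arenes derive from one pentasubstituted bromoarene 6, made from 4-bromo-2,6-difluorobenzaldehyde by SNAr, fluorine-directed ortho-lithiation/formylation and a second SNAr.
4. Ring order: the pyridine ring of the isoquinoline (Sonogashira, imine annulation) is built before the aldol; the two oxygen rings are formed together in the final step.

Assumption: the target SMILES is read as acetal carbon R, O-bearing benzylic carbon R, acetyl-bearing carbon S, which corresponds to a (3S,4R) anti-aldol in open-chain butan-2-one numbering.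

**Step 1**
Reactants: 1 4-bromo-2,6-difluorobenzaldehyde
Product: 2 2-(benzyloxy)-4-bromo-6-fluorobenzaldehyde
Conditions: BnOH (1.0 equiv), NaH (1.05 equiv), THF, −20 → 0 °C
Reagents that add atoms: benzyl alcohol, OCc1ccccc1
Why: SNAr of one of two equivalent fluorides ortho to the formyl group by benzyloxide; the new alkoxy donor deactivates the ring so substitution stops at the mono-ether.

**Step 2**
Reactants: 2 2-(benzyloxy)-4-bromo-6-fluorobenzaldehyde
Product: 3 2-[2-(benzyloxy)-4-bromo-6-fluorophenyl]-1,3-dioxolane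
Conditions: HOCH2CH2OH, TsOH·H2O (cat.), toluene, reflux, Dean–Stark
Reagents that add atoms: ethane-1,2-diol, OCCO
Why: Acid-catalysed acetalisation with azeotropic water removal masks the aldehyde (the later ring-A 3-formyl and isoquinoline 7-formyl carbon) against the amide base of the next step.

**Step 3**
Reactants: 3 2-[2-(benzyloxy)-4-bromo-6-fluorophenyl]-1,3-dioxolane
Product: 5 4-(benzyloxy)-6-bromo-3-(1,3-dioxolan-2-yl)-2-fluorobenzaldehyde, via aryllithium 4 (not isolated)
Conditions: LiN(iPr)2 (1.15 equiv), THF, −78 °C; DMF, −78 °C; AcOH quench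
Reagents that add atoms: N,N-dimethylformamide, CN(C)C=O
Why: Directed ortho-metalation removes the most acidic ring proton, the one flanked by F and Br (as in the standard preparation of 2-bromo-6-fluorobenzaldehyde), and the aryllithium, kept at −78 °C to avoid benzyne formation, is formylated by DMF.

**Step 4**
Reactants: 5 4-(benzyloxy)-6-bromo-3-(1,3-dioxolan-2-yl)-2-fluorobenzaldehyde
Product: 6 4-(benzyloxy)-6-bromo-3-(1,3-dioxolan-2-yl)-2-methoxybenzaldehyde
Conditions: NaOMe (1.2 equiv), MeOH/THF, 0 °C → rt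
Reagents that add atoms: sodium methoxide, [Na+].[O-]C
Why: SNAr of the fluoride ortho to the new formyl group by methoxide (fluoride is displaced far faster than the ortho bromide), which places OMe between the two formyl carbons as the target requires.

**Step 5**
Reactants: 6 4-(benzyloxy)-6-bromo-3-(1,3-dioxolan-2-yl)-2-methoxybenzaldehyde
Product: 7 4-(benzyloxy)-3-(1,3-dioxolan-2-yl)-2-methoxy-6-(prop-1-yn-1-yl)benzaldehyde
Conditions: propyne (3 equiv, THF solution), PdCl2(PPh3)2 (3 mol%), CuI (5 mol%), Et3N, THF, 50 °C, sealed tube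
Reagents that add atoms: propyne, CC#C
Why: Sonogashira coupling of an aryl bromide activated by the ortho formyl group installs the three carbons that become C4, C3 and the 3-methyl group of the isoquinoline.

**Step 6**
Reactants: 7 4-(benzyloxy)-3-(1,3-dioxolan-2-yl)-2-methoxy-6-(prop-1-yn-1-yl)benzaldehyde
Product: 9 6-(benzyloxy)-7-(1,3-dioxolan-2-yl)-8-methoxy-3-methylisoquinoline, via tert-butyl imine 8 (not isolated)
Conditions: t-BuNH2 (excess), 4 Å MS, CH2Cl2, rt; evaporate; CuI (10 mol%), DMF, 100 °C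
Reagents that add atoms: tert-butylamine, CC(C)(C)N
Why: Larock-type isoquinoline synthesis, in which copper-activated 6-endo attack of the imine nitrogen on the alkyne is followed by loss of the tert-butyl group as isobutene to aromatise the pyridine ring.

**Step 7**
Reactants: 9 6-(benzyloxy)-7-(1,3-dioxolan-2-yl)-8-methoxy-3-methylisoquinoline
Product: 10 6-(benzyloxy)-8-methoxy-3-methylisoquinoline-7-carbaldehyde
Conditions: 2 M aq. HCl/THF (1:2), rt; then NaHCO3
Reagents that add atoms: water, O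
Why: Acid hydrolysis of the dioxolane on an aryl carbon flanked by two alkoxy groups releases the non-enolisable aldol acceptor, while the benzyl ether is inert to aqueous acid.

**Step 8**
Reactants: 6 4-(benzyloxy)-6-bromo-3-(1,3-dioxolan-2-yl)-2-methoxybenzaldehyde
Product: 11 2,2'-[4-(benzyloxy)-6-bromo-2-methoxy-1,3-phenylene]bis(1,3-dioxolane)
Conditions: HOCH2CH2OH, TsOH·H2O (cat.), toluene, reflux, Dean–Stark
Reagents that add atoms: ethane-1,2-diol, OCCO
Why: A second acetalisation masks the formyl group that will become the acetal carbon, so that the ring-A donor carries no free electrophile.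

**Step 9**
Reactants: 11 2,2'-[4-(benzyloxy)-6-bromo-2-methoxy-1,3-phenylene]bis(1,3-dioxolane)
Product: 12 ethyl 2-[5-(benzyloxy)-2,4-bis(1,3-dioxolan-2-yl)-3-methoxyphenyl]acetate
Conditions: BrZnCH2CO2Et (1.5 equiv), Pd2(dba)3 (2.5 mol%), XPhos (6 mol%), THF, 60 °C
Reagents that add atoms: (2-ethoxy-2-oxoethyl)zinc bromide, CCOC(=O)C[Zn]Br
Why: Negishi-type α-arylation with the Reformatsky reagent is a near-neutral way to attach the acetate unit to a mono-ortho-substituted aryl bromide and leaves both acetals and the benzyl ether untouched.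

**Step 10**
Reactants: 12 ethyl 2-[5-(benzyloxy)-2,4-bis(1,3-dioxolan-2-yl)-3-methoxyphenyl]acetate
Product: 13 2-[5-(benzyloxy)-2,4-bis(1,3-dioxolan-2-yl)-3-methoxyphenyl]acetic acid
Conditions: LiOH·H2O, THF/MeOH/H2O, rt; AcOH to pH 5, 0 °C
Reagents that add atoms: lithium hydroxide, [Li+].[OH-]
Why: Saponification of an unhindered ethyl arylacetate, with only a brief cold acidification to pH 5 so the aryl dioxolanes survive.

**Step 11**
Reactants: 13 2-[5-(benzyloxy)-2,4-bis(1,3-dioxolan-2-yl)-3-methoxyphenyl]acetic acid; 14 (4S)-4-benzyl-1,3-thiazolidine-2-thione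
Product: 15 (4S)-4-benzyl-3-{[5-(benzyloxy)-2,4-bis(1,3-dioxolan-2-yl)-3-methoxyphenyl]acetyl}-1,3-thiazolidine-2-thione
Conditions: EDC·HCl (1.3 equiv), DMAP (0.2 equiv), CH2Cl2, 0 °C → rt
Reagents that add atoms: none
Why: Carbodiimide/DMAP N-acylation of the thiazolidinethione attaches the chiral auxiliary under conditions that do not touch the acetals.

**Step 12**
Reactants: 15 (4S)-4-benzyl-3-{[5-(benzyloxy)-2,4-bis(1,3-dioxolan-2-yl)-3-methoxyphenyl]acetyl}-1,3-thiazolidine-2-thione; 10 6-(benzyloxy)-8-methoxy-3-methylisoquinoline-7-carbaldehyde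
Product: 17 (4S)-4-benzyl-3-[(2S,3R)-2-[5-(benzyloxy)-2,4-bis(1,3-dioxolan-2-yl)-3-methoxyphenyl]-3-[6-(benzyloxy)-8-methoxy-3-methylisoquinolin-7-yl]-3-(trimethylsilyloxy)propanoyl]-1,3-thiazolidine-2-thione, via magnesium Z-enolate 16 (not isolated)
Conditions: MgBr2·OEt2 (0.3 equiv), Et3N (2.5 equiv), TMSCl (1.8 equiv), EtOAc, rt, 24–48 h; pH 7 buffer work-up; Et3N-deactivated silica
Reagents that add atoms: chlorotrimethylsilane, C[Si](C)(C)Cl
Why: Evans magnesium-halide-catalysed direct anti-aldol, in which soft enolisation of the acidic arylacetyl thioimide gives the Z-enolate that adds to the non-enolisable aldehyde and is trapped irreversibly as the silyl ether; the (S)-benzyl thiazolidinethione gives the "Evans-anti" adduct, setting the aryl-bearing α-carbon as S and the carbinol carbon as R.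

**Step 13**
Reactants: 17 (4S)-4-benzyl-3-[(2S,3R)-2-[5-(benzyloxy)-2,4-bis(1,3-dioxolan-2-yl)-3-methoxyphenyl]-3-[6-(benzyloxy)-8-methoxy-3-methylisoquinolin-7-yl]-3-(trimethylsilyloxy)propanoyl]-1,3-thiazolidine-2-thione
Product: 18 (2S,3R)-2-[5-(benzyloxy)-2,4-bis(1,3-dioxolan-2-yl)-3-methoxyphenyl]-3-[6-(benzyloxy)-8-methoxy-3-methylisoquinolin-7-yl]-N-methoxy-N-methyl-3-(trimethylsilyloxy)propanamide
Conditions: MeNH(OMe)·HCl (3 equiv), imidazole (5 equiv), CH2Cl2, rt
Reagents that add atoms: N,O-dimethylhydroxylamine hydrochloride, CNOC.Cl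
Why: Aminolysis of the highly activated N-acyl thiazolidinethione under weakly basic conditions gives the Weinreb amide without Lewis acid, so the acetals, the silyl ether and the α-stereocentre are preserved and the auxiliary is recovered.

**Step 14**
Reactants: 18 (2S,3R)-2-[5-(benzyloxy)-2,4-bis(1,3-dioxolan-2-yl)-3-methoxyphenyl]-3-[6-(benzyloxy)-8-methoxy-3-methylisoquinolin-7-yl]-N-methoxy-N-methyl-3-(trimethylsilyloxy)propanamide
Product: 20 (3S,4R)-3-[5-(benzyloxy)-2,4-bis(1,3-dioxolan-2-yl)-3-methoxyphenyl]-4-[6-(benzyloxy)-8-methoxy-3-methylisoquinolin-7-yl]-4-(trimethylsilyloxy)butan-2-one, via magnesium hemiaminal chelate 19 (not isolated)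
Conditions: MeMgBr (3 equiv), THF, −78 → 0 °C; AcOH/THF quench at −78 °C
Reagents that add atoms: methylmagnesium bromide, C[Mg]Br
Why: Weinreb ketone synthesis, in which the chelated tetrahedral adduct persists until the acidic quench, so the epimerisable α-aryl ketone is never exposed to base and over-addition is excluded.

**Step 15**
Reactants: 20 (3S,4R)-3-[5-(benzyloxy)-2,4-bis(1,3-dioxolan-2-yl)-3-methoxyphenyl]-4-[6-(benzyloxy)-8-methoxy-3-methylisoquinolin-7-yl]-4-(trimethylsilyloxy)butan-2-one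
Product: 21 (3S,4R)-3-[2,4-bis(1,3-dioxolan-2-yl)-5-hydroxy-3-methoxyphenyl]-4-(6-hydroxy-8-methoxy-3-methylisoquinolin-7-yl)-4-(trimethylsilyloxy)butan-2-one
Conditions: H2 (1 atm), 10% Pd/C, EtOAc, rt, monitored
Reagents that add atoms: none
Why: Hydrogenolysis of the two aryl benzyl ethers under neutral conditions is much faster than cleavage of the hindered aryl dioxolanes or the benzylic silyl ether, and is done while both aldehydes are still masked.

**Step 16**
Reactants: 21 (3S,4R)-3-[2,4-bis(1,3-dioxolan-2-yl)-5-hydroxy-3-methoxyphenyl]-4-(6-hydroxy-8-methoxy-3-methylisoquinolin-7-yl)-4-(trimethylsilyloxy)butan-2-one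
Product: 24 target CNP0584953.1 (acetal carbon R; O-bearing benzylic carbon R; acetyl-bearing carbon S), via hydroxy dialdehyde 22 (not isolated), via lactol 23 (not isolated)
Conditions: 0.5 M aq. HCl/THF (1:3), 0 °C → rt; then NaHCO3
Reagents that add atoms: water, O
Why: Acid-catalysed deprotection/acetalisation cascade, in which dilute acid removes the TMS ether and both dioxolanes, the formyl group ortho to the side chain closes onto the secondary alcohol to a six-membered lactol, and its oxocarbenium ion is captured by the isoquinoline 6-OH; the acetal carbon is forced to R by the cis-bridging geometry from the fixed carbinol centre, and the other two stereocentres are not touched.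

**Compound list**
1 | 4-bromo-2,6-difluorobenzaldehyde | O=Cc1c(F)cc(Br)cc1F | starting material
2 | 2-(benzyloxy)-4-bromo-6-fluorobenzaldehyde | O=Cc1c(F)cc(Br)cc1OCc1ccccc1 | intermediate
3 | 2-[2-(benzyloxy)-4-bromo-6-fluorophenyl]-1,3-dioxolane | Fc1cc(Br)cc(OCc2ccccc2)c1C1OCCO1 | intermediate
4 | [4-(benzyloxy)-6-bromo-3-(1,3-dioxolan-2-yl)-2-fluorophenyl]lithium | [Li]c1c(F)c(C2OCCO2)c(OCc2ccccc2)cc1Br | intermediate
5 | 4-(benzyloxy)-6-bromo-3-(1,3-dioxolan-2-yl)-2-fluorobenzaldehyde | O=Cc1c(F)c(C2OCCO2)c(OCc2ccccc2)cc1Br | intermediate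
6 | 4-(benzyloxy)-6-bromo-3-(1,3-dioxolan-2-yl)-2-methoxybenzaldehyde | O=Cc1c(OC)c(C2OCCO2)c(OCc2ccccc2)cc1Br | intermediate
7 | 4-(benzyloxy)-3-(1,3-dioxolan-2-yl)-2-methoxy-6-(prop-1-yn-1-yl)benzaldehyde | O=Cc1c(OC)c(C2OCCO2)c(OCc2ccccc2)cc1C#CC | intermediate
8 | (E)-N-tert-butyl-1-[4-(benzyloxy)-3-(1,3-dioxolan-2-yl)-2-methoxy-6-(prop-1-yn-1-yl)phenyl]methanimine | CC#Cc1cc(OCc2ccccc2)c(C2OCCO2)c(OC)c1/C=N/C(C)(C)C | intermediate
9 | 6-(benzyloxy)-7-(1,3-dioxolan-2-yl)-8-methoxy-3-methylisoquinoline | Cc1cc2cc(OCc3ccccc3)c(C3OCCO3)c(OC)c2cn1 | intermediate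
10 | 6-(benzyloxy)-8-methoxy-3-methylisoquinoline-7-carbaldehyde | Cc1cc2cc(OCc3ccccc3)c(C=O)c(OC)c2cn1 | intermediate
11 | 2,2'-[4-(benzyloxy)-6-bromo-2-methoxy-1,3-phenylene]bis(1,3-dioxolane) | COc1c(C2OCCO2)c(Br)cc(OCc2ccccc2)c1C1OCCO1 | intermediate
12 | ethyl 2-[5-(benzyloxy)-2,4-bis(1,3-dioxolan-2-yl)-3-methoxyphenyl]acetate | CCOC(=O)Cc1cc(OCc2ccccc2)c(C2OCCO2)c(OC)c1C1OCCO1 | intermediate
13 | 2-[5-(benzyloxy)-2,4-bis(1,3-dioxolan-2-yl)-3-methoxyphenyl]acetic acid | OC(=O)Cc1cc(OCc2ccccc2)c(C2OCCO2)c(OC)c1C1OCCO1 | intermediate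
14 | (4S)-4-benzyl-1,3-thiazolidine-2-thione | S=C1SC[C@H](Cc2ccccc2)N1 | starting material
15 | (4S)-4-benzyl-3-{[5-(benzyloxy)-2,4-bis(1,3-dioxolan-2-yl)-3-methoxyphenyl]acetyl}-1,3-thiazolidine-2-thione | S=C1SC[C@H](Cc2ccccc2)N1C(=O)Cc1cc(OCc2ccccc2)c(C2OCCO2)c(OC)c1C1OCCO1 | intermediate
16 | bromomagnesium (Z)-enolate of 15 (Mg on the enolate oxygen; aryl cis to O) | S=C1SC[C@H](Cc2ccccc2)N1/C(O[Mg]Br)=C/c1cc(OCc2ccccc2)c(C2OCCO2)c(OC)c1C1OCCO1 | intermediate
17 | (4S)-4-benzyl-3-[(2S,3R)-2-[5-(benzyloxy)-2,4-bis(1,3-dioxolan-2-yl)-3-methoxyphenyl]-3-[6-(benzyloxy)-8-methoxy-3-methylisoquinolin-7-yl]-3-(trimethylsilyloxy)propanoyl]-1,3-thiazolidine-2-thione | S=C1SC[C@H](Cc2ccccc2)N1C(=O)[C@@H](c1cc(OCc2ccccc2)c(C2OCCO2)c(OC)c1C1OCCO1)[C@@H](O[Si](C)(C)C)c1c(OCc2ccccc2)cc2cc(C)ncc2c1OC | intermediate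
18 | (2S,3R)-2-[5-(benzyloxy)-2,4-bis(1,3-dioxolan-2-yl)-3-methoxyphenyl]-3-[6-(benzyloxy)-8-methoxy-3-methylisoquinolin-7-yl]-N-methoxy-N-methyl-3-(trimethylsilyloxy)propanamide | CON(C)C(=O)[C@@H](c1cc(OCc2ccccc2)c(C2OCCO2)c(OC)c1C1OCCO1)[C@@H](O[Si](C)(C)C)c1c(OCc2ccccc2)cc2cc(C)ncc2c1OC | intermediate
19 | bromomagnesium alkoxide of the tetrahedral MeMgBr adduct of 18 (N-methoxy-N-methyl hemiaminal; side-chain configuration as in 18) | CON(C)C(C)(O[Mg]Br)[C@@H](c1cc(OCc2ccccc2)c(C2OCCO2)c(OC)c1C1OCCO1)[C@@H](O[Si](C)(C)C)c1c(OCc2ccccc2)cc2cc(C)ncc2c1OC | intermediate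
20 | (3S,4R)-3-[5-(benzyloxy)-2,4-bis(1,3-dioxolan-2-yl)-3-methoxyphenyl]-4-[6-(benzyloxy)-8-methoxy-3-methylisoquinolin-7-yl]-4-(trimethylsilyloxy)butan-2-one | CC(=O)[C@@H](c1cc(OCc2ccccc2)c(C2OCCO2)c(OC)c1C1OCCO1)[C@@H](O[Si](C)(C)C)c1c(OCc2ccccc2)cc2cc(C)ncc2c1OC | intermediate
21 | (3S,4R)-3-[2,4-bis(1,3-dioxolan-2-yl)-5-hydroxy-3-methoxyphenyl]-4-(6-hydroxy-8-methoxy-3-methylisoquinolin-7-yl)-4-(trimethylsilyloxy)butan-2-one | CC(=O)[C@@H](c1cc(O)c(C2OCCO2)c(OC)c1C1OCCO1)[C@@H](O[Si](C)(C)C)c1c(O)cc2cc(C)ncc2c1OC | intermediate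
22 | (3S,4R)-3-(2,4-diformyl-5-hydroxy-3-methoxyphenyl)-4-hydroxy-4-(6-hydroxy-8-methoxy-3-methylisoquinolin-7-yl)butan-2-one | CC(=O)[C@@H](c1cc(O)c(C=O)c(OC)c1C=O)[C@@H](O)c1c(O)cc2cc(C)ncc2c1OC | intermediate
23 | (3R,4S)-4-acetyl-1,6-dihydroxy-3-(6-hydroxy-8-methoxy-3-methylisoquinolin-7-yl)-8-methoxy-3,4-dihydro-1H-isochromene-7-carbaldehyde (lactol; both C1 epimers) | CC(=O)[C@H]1c2cc(O)c(C=O)c(OC)c2C(O)O[C@H]1c1c(O)cc2cc(C)ncc2c1OC | intermediate
24 | target CNP0584953.1: 2,6-dioxabicyclo[3.3.1]nonane core fused to ring A (hydroxy-methoxy-benzaldehyde) and ring B (methoxy-methylisoquinoline); acetal CH (R); isoquinolinyl O–CH (R); acetyl-bearing CH (S) | COc1c(C=O)c(O)cc2c1[C@H]1Oc3cc4cc(C)ncc4c(OC)c3[C@H](O1)[C@H]2C(C)=O | target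

**Totals**
Total step count: 16. Longest linear sequence: 13 steps (steps 1–4, 8–11, 12–16).

**Three steps most likely to fail**

Step 12 (aldol). Both partners are congested (the aldehyde is flanked by two alkoxy groups, the enolate carbon by an ortho-substituted arene). The facial and anti selectivity are extrapolated from propionyl thioimides. The MgBr2/TMSCl couple may also attack the electron-rich aryl dioxolanes. Fallback: replace the aldol by a carbonyl allylation followed by Wacker oxidation. It sets out from bromide 11 (with aldehyde 10). Sonogashira coupling of 11 with propyne (PdCl2(PPh3)2, CuI, Et3N) gives the aryl propyne F1. A ruthenium-catalysed, 2-propanol-mediated anti-(α-aryl)allylation of 10 with F1 follows, the alkyne serving as allylmetal equivalent (RuH2(CO)(PPh3)3, the appropriate enantiomer of 1-[2-(dicyclohexylphosphino)ferrocenyl]ethyldi-tert-butylphosphine, Bu4NI). This gives the anti homoallylic alcohol F2 with the same two stereocentres. TMSCl/imidazole gives the silyl ether F3, and a buffered Wacker oxidation of the terminal alkene (PdCl2, CuCl, O2, DMF/H2O) comes back to the route at ketone 20.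

Step 14 (MeMgBr on the Weinreb amide). The amide is very hindered and its α-aryl proton is acidic, so slow addition and competing deprotonation (loss of the α-stereocentre) are possible. Fallback: avoid the basic organometallic altogether. It sets out from 17. Thiolysis with EtSH/imidazole in CH2Cl2 gives the S-ethyl thioester F4. Fukuyama coupling (MeZnI, PdCl2(PPh3)2, toluene/THF, rt) then gives the methyl ketone under non-basic conditions and comes back to the route at 20.

Step 16 (final cascade). The free α-aryl ketone can enolise in acid, which would epimerise the acetyl-bearing carbon. It can also condense with the unmasked ortho-formyl group to a 2-benzopyrylium or naphthol by-product before the acetal closes. Fallback: form the acetal before the ketone exists and oxidise last. It sets out from 20. Reduction with NaBH4/CeCl3·7H2O in MeOH/THF at −40 °C gives the secondary carbinol F5. Ac2O/pyridine/DMAP gives the acetate F6, and H2 over Pd/C gives the bis-phenol F7. The same dilute HCl/THF treatment then gives the bridged acetal acetate F8; no ketone is present, and the acetate keeps the extra hydroxyl from competing for the aldehyde. K2CO3/MeOH gives the bridged acetal carbinol F9, with no epimerisable centre at this stage. Dess–Martin periodinane buffered with NaHCO3 in CH2Cl2 then oxidises F9 to the ketone and comes back to the route at target 24.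

**Further compounds**
F1 | step 12 | 2,2'-[4-(benzyloxy)-2-methoxy-6-(prop-1-yn-1-yl)-1,3-phenylene]bis(1,3-dioxolane) | CC#Cc1cc(OCc2ccccc2)c(C2OCCO2)c(OC)c1C1OCCO1
F2 | step 12 | (1R,2S)-2-[5-(benzyloxy)-2,4-bis(1,3-dioxolan-2-yl)-3-methoxyphenyl]-1-[6-(benzyloxy)-8-methoxy-3-methylisoquinolin-7-yl]but-3-en-1-ol | C=C[C@@H](c1cc(OCc2ccccc2)c(C2OCCO2)c(OC)c1C1OCCO1)[C@@H](O)c1c(OCc2ccccc2)cc2cc(C)ncc2c1OC
F3 | step 12 | trimethylsilyl ether of F2 (same configuration) | C=C[C@@H](c1cc(OCc2ccccc2)c(C2OCCO2)c(OC)c1C1OCCO1)[C@@H](O[Si](C)(C)C)c1c(OCc2ccccc2)cc2cc(C)ncc2c1OC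
F4 | step 14 | S-ethyl (2S,3R)-2-[5-(benzyloxy)-2,4-bis(1,3-dioxolan-2-yl)-3-methoxyphenyl]-3-[6-(benzyloxy)-8-methoxy-3-methylisoquinolin-7-yl]-3-(trimethylsilyloxy)propanethioate | CCSC(=O)[C@@H](c1cc(OCc2ccccc2)c(C2OCCO2)c(OC)c1C1OCCO1)[C@@H](O[Si](C)(C)C)c1c(OCc2ccccc2)cc2cc(C)ncc2c1OC
F5 | step 16 | butan-2-ol obtained by reducing the ketone of 20 (carbinol epimers; other two centres arranged as in 20) | CC(O)[C@@H](c1cc(OCc2ccccc2)c(C2OCCO2)c(OC)c1C1OCCO1)[C@@H](O[Si](C)(C)C)c1c(OCc2ccccc2)cc2cc(C)ncc2c1OC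
F6 | step 16 | acetate ester of F5 | CC(OC(C)=O)[C@@H](c1cc(OCc2ccccc2)c(C2OCCO2)c(OC)c1C1OCCO1)[C@@H](O[Si](C)(C)C)c1c(OCc2ccccc2)cc2cc(C)ncc2c1OC
F7 | step 16 | bis-phenol from F6 after removal of both benzyl groups | CC(OC(C)=O)[C@@H](c1cc(O)c(C2OCCO2)c(OC)c1C1OCCO1)[C@@H](O[Si](C)(C)C)c1c(O)cc2cc(C)ncc2c1OC
F8 | step 16 | bridged acetal of the target skeleton bearing 1-acetoxyethyl in place of acetyl | COc1c(C=O)c(O)cc2c1[C@H]1Oc3cc4cc(C)ncc4c(OC)c3[C@H](O1)[C@H]2C(C)OC(C)=O
F9 | step 16 | bridged acetal of the target skeleton bearing 1-hydroxyethyl in place of acetyl | COc1c(C=O)c(O)cc2c1[C@H]1Oc3cc4cc(C)ncc4c(OC)c3[C@H](O1)[C@H]2C(C)O
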